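The product of this flask comes in two forms, target and its isomer, and we want the isomer's part of the pair at each asked time.

| flask | substrate | coupling partner | remark | time |
|---|---|---|---|---|
| zeta | 10 mM | 0.95 equiv | the very flask that is asked about, followed so far |  |
| beta | 5 mM | 0.95 equiv | run made earlier |  |
| flask | 10 mM | 0.950 equiv |  | 4.0 min |

- zeta (time / s: isomer of the product / %, target / %, substrate / %): 10.0: 1.2, 1.2, 83.6; 20.0: 1.0, 1.7, 71.9; 30.0: 0.4, 2.1, 62.7; 50.0: 1.0, 3.5, 50.1; 80.0: 2.7, 4.9, 38.1; 90.0: 2.5, 3.9, 35.7; 120: 2.4, 5.6, 29.7
- beta (time / min: isomer of the product / %, target / %, substrate / %): 0.200: 0.6, 1.7, 88.5; 0.667: 1.8, 1.7, 70.8; 1.00: 1.8, 2.3, 62.5; 1.50: 1.9, 2.2, 52.4; 2.50: 2.3, 3.5, 40.4; 3.00: 2.9, 4.4, 36.4; 4.00: 2.9, 4.9, 29.9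

(scatter of a reading: 0.5 percentage points)

- share of isomer of the product in isomer of the product plus target at 10 s
- share of isomer of the product in isomer of the product plus target at 40 s
- share of isomer of the product in isomer of the product plus target at 4.0 min

- a reading or a percentage of target counts all its forms, free or not
- a reading of substrate is of its free form alone

We build the flask up one process at a time, starting with the main step. Substrate meets coupling partner nearly one to one, so we count turnovers n: the substrate charged over the substrate left, less one, which for a second-order step grows evenly with time. The zeta run reaches n = 2.37 at 120 s. The beta run, at half the charge, reaches 2.34 at twice that time. In the flask, which is the zeta run carried on, n therefore climbs 0.0197 s⁻¹, a time constant τ of 50.7 s. This gives n = 0.197 at 10 s, 0.788 at 40 s and 4.73 at 4.0 min, twice the last count read.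

Next we add a split: what reaches the pair divides between target and isomer at a fixed ratio (a selectivity), so the share stays put while n runs. Summed over both runs, the readings give 36.8%; this is the split share f, the isomer's part of the pair.

Last comes the rest. By 120 s the zeta run has lost 70.3% of its free substrate but shows 8.00% as the pair. A loss ahead of the split leaves f untouched, whereas a slow loss of target, with the isomer kept, raises the share as n grows. From n = 1.48 on, the readings of both runs give 36.6%, so they show no rise over f, at a scatter of 0.5 percentage points per reading. We commit to f at each asked time, least firmly at 4.0 min.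

The forecast gives 37%, 37% and 37%, the last within 29% to 45%: “This suggests parallel formation at a fixed ratio”.

The flask gives 36.2% at 10 s, 36.2% at 40 s and 38.9% at 4.0 min.

    substrate + coupling partner → intermediate + by-product (k = 2.00 M⁻¹ s⁻¹)
    intermediate ⇌ target (K = 13.0, k = 0.120 s⁻¹)
    intermediate ⇌ isomer of the product (K = 130, k = 0.0680 s⁻¹)
    substrate + target ⇌ idle adduct, settled at all times (K = 2600 M⁻¹)
    intermediate → side product (k = 1.40 s⁻¹)
    crystals ⇌ by-product, rate k6*(cs6 - [by-product]) while solid is left; crystals form when [by-product] > cs6 (solubility = 2.60 mM, k = 4.70 s⁻¹)

Target, all its forms counted, peaks at 4.98% after 3.13 min and stands at 4.89% at 4.0 min. Applied to that target, f gives 2.85% of isomer against 3.11% in the flask, so the share ends 2.1 points above f. In the neighbour flask with 1.60 equiv of coupling partner, 2.96% of the substrate is left at 4.0 min. There f, applied to 4.21% of target, gives 2.45% of isomer, while that flask holds 3.83%, a share of 47.7%.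

(The readings are calculated with constants of no real substance; the scatter is artificial.)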